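Two questions were asked of this flask, one early and one late, and I treated the late one as bookkeeping rather than as a matter of rates.

- dawn: G 0.68 M; Q 1.3 equiv; L 15 mol%; the very flask that is asked about, followed so far
- flask: G 0.68 M; Q 1.30 equiv; L 15 mol%; time 6.0 h

dawn run (percent of the G charged)

| time / min | E / % | J / % | G / % |
|---|---|---|---|
| 15.0 | 43.1 | 9.0 | 31.6 |
| 40.0 | 65.6 | 23.9 | 4.2 |
| 80.0 | 68.7 | 29.9 | 0.5 |
| 120 | 66.9 | 31.2 | 0 |

(scatter of a reading: 0.5 percentage points)

1. ratio of E to J at 3.0 min
2. ratio of E to J at 6.0 h



The readings above were my table. I supposed that each E had cost one Q and each J two, and from each row I worked out the Q tally [E] + 2[J], the Q spent in percent of the G charged. Going down the rows it read 61.1%, 113%, 128% and 129%. It climbed and then levelled off just under the 130% charged. The last row left 0.7 percentage points of Q, less than the tally's own scatter of 1.1 points.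

Q charged was less than two per G, so on this tally Q was the limiting reagent for turning E into J. My first round took E and J together as the whole of G. J then equals the Q excess, the Q charged beyond one per G, 30.0%, and the ratio is 2.33.

For the second round I put that answer back against the last two rows, which on average fell 1.4 points short of the G charged. Supposing that this shortfall had taken no Q, I raised J to 31.4% and lowered E to 67.2%, which gave 2.14.

The tally gave me nothing for the early question. I noted only that E to J read 4.79 in the first row and fell down every row.

The forecast, which called the late fall of E “barely above noise”, gave 23 (13 to 40) and 1.7 (1.25 to 2.2), the second lower than my 2.14.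

The flask gave 25.3 and 2.18.

    L + Z ⇌ X (K = 13.0 /M, k = 3.40 /M/min)
    Q + E → J (k = 0.0450 /M/min)
    Q + X → L + E (k = 3.00 /M/min)
    G + L → L + Z (k = 0.830 /M/min)

At 6.00 h the flask held E 67.8%, J 31.1% and Q 0% of its charge, J being 1.1 points more than the Q excess of 30.0%. In the neighbour charged with 2.20 equiv the same reckoning gave an excess of 120%, more than the G charged. My tally therefore counted each G as J and left 9.09% of that flask's Q. That neighbour ended with J 97.8%, E 2.22% and Q 10.1% of its charge, a ratio of 0.0227.

The numbers in the tables stem from a simulated flask with made-up constants, and the scatter is random.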